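**Assumption:** The target is taken with the absolute configuration drawn, (2S,3R,4R) on the tetrahydrofuran. The chiral NHC enantiomer is chosen to give the (R)-adduct 3. The benzylic carbinol centre in 7 and 8 is left undefined because it is re-set in Step 5.

**Retrosynthesis**
- The 2-aryl tetrahydrofuran is closed last, by cationic cyclodehydration of a 1,4-diol. The 3,4-cis substituents force the aryl group trans to both neighbours.
- The triol comes from LiAlH4 opening of a trans-3,4-disubstituted γ-butyrolactone.
- The C7–C8 bond is formed by a lactone-enolate aldol with 3,4,5-trimethoxybenzaldehyde, anti to the β-substituent.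
- The β-aroyl lactone comes from an asymmetric NHC-catalysed Stetter addition of veratraldehyde to butenolide, which sets the first stereocentre.
- The lactone ring is already present in butenolide. The THF ring is formed in the second-to-last step.

**Route**

**Step 1**
Reactants: 1 (3,4-dimethoxybenzaldehyde), 2 (furan-2(5H)-one)
Product: 3, (R)-4-(3,4-dimethoxybenzoyl)dihydrofuran-2(3H)-one
Conditions: chiral aminoindanol-derived N-C6F5 triazolium salt (10 mol %), DIPEA (10 mol %), toluene, 25 °C
Reagents that add atoms: none
Why: Proposed new method: the triazolylidene and 1 give a Breslow intermediate (an acyl-anion equivalent). It adds to the β-carbon of the planar butenolide, and the catalyst pocket selects the enantioface. The lactone enolate is protonated and the ketone released with carbene turnover. The closest known reaction is the intermolecular asymmetric Stetter reaction of aromatic aldehydes with enones, acrylates and nitroalkenes, extended here to an unsaturated γ-lactone. It forms the C7′–C8′ bond and sets C8′ (R).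

**Step 2**
Reactants: 3, 4 (ethane-1,2-dithiol)
Product: 5, (R)-4-[2-(3,4-dimethoxyphenyl)-1,3-dithiolan-2-yl]oxolan-2-one
Conditions: BF3·OEt2, CH2Cl2, 0 °C → 25 °C
Reagents that add atoms: ethane-1,2-dithiol, SCCS
Why: Thioketalization removes the acidic α-H of the ketone. This prevents enolization and E1cB ring-opening of the β-acyloxy ketone in the next step and keeps C8′ configurationally stable.

**Step 3**
Reactants: 5, 6 (3,4,5-trimethoxybenzaldehyde)
Product: 7, (3S,4R)-4-[2-(3,4-dimethoxyphenyl)-1,3-dithiolan-2-yl]-3-[hydroxy(3,4,5-trimethoxyphenyl)methyl]oxolan-2-one (carbinol epimers)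
Conditions: LiHMDS (1.1 equiv), THF, −78 °C; then 6, −78 °C; aqueous NH4Cl
Reagents that add atoms: none (6 is a reactant)
Why: Lactone enolate aldol addition. The aldehyde approaches anti to the bulky β-dithiolanyl group, giving the trans-3,4 lactone, which sets C8. The carbinol epimers converge in Step 5.

**Step 4**
Reactants: 7
Product: 8, (2R,3R)-2-[2-(3,4-dimethoxyphenyl)-1,3-dithiolan-2-yl]-3-[hydroxy(3,4,5-trimethoxyphenyl)methyl]butane-1,4-diol
Conditions: LiAlH4 (2.5 equiv), THF, 0 °C → 25 °C
Reagents that add atoms: none (hydride adds H only)
Why: Hydride reduction of the lactone to the diol. The thioketal and aryl ethers are untouched, and no stereocentre is altered.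

**Step 5**
Reactants: 8
Product: 9, {(2S,3R,4R)-4-[2-(3,4-dimethoxyphenyl)-1,3-dithiolan-2-yl]-2-(3,4,5-trimethoxyphenyl)tetrahydrofuran-3-yl}methanol
Conditions: p-TsOH·H2O (10 mol %), CH2Cl2 (0.01 M), 0 °C → 25 °C
Reagents that add atoms: none
Why: Acid-catalysed dehydrative etherification. The electron-rich benzylic cation at C7 is captured by the C9′ hydroxyl (5-exo; the C9 hydroxyl would give an oxetane). The cis C3/C4 substituents leave one face open, so the aryl group ends up trans to both, setting C7 as (S).

**Step 6**
Reactants: 9, 10 (water)
Product: 11, magnone B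
Conditions: MeI (20 equiv), CaCO3 (5 equiv), MeCN/H2O 9:1, 50 °C
Reagents that add atoms: water, O
Why: Alkylative dithioacetal hydrolysis. S-methylation activates the thioketal and water delivers the carbonyl oxygen under buffered, near-neutral conditions. The epimerizable C4–H and the benzylic ether are preserved, giving the aroyl ketone and the free primary alcohol.

**Compound list**
1 | 3,4-dimethoxybenzaldehyde | COc1ccc(C=O)cc1OC | starting material
2 | furan-2(5H)-one | O=C1C=CCO1 | starting material
3 | (R)-4-(3,4-dimethoxybenzoyl)dihydrofuran-2(3H)-one | O=C1C[C@@H](C(=O)c2ccc(OC)c(OC)c2)CO1 | intermediate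
4 | ethane-1,2-dithiol | SCCS | starting material (reagent)
5 | (R)-4-[2-(3,4-dimethoxyphenyl)-1,3-dithiolan-2-yl]oxolan-2-one | O=C1C[C@@H](C2(c3ccc(OC)c(OC)c3)SCCS2)CO1 | intermediate
6 | 3,4,5-trimethoxybenzaldehyde | COc1cc(C=O)cc(OC)c1OC | starting material
7 | (3S,4R)-lactone aldol adduct (carbinol epimeric mixture) | O=C1OC[C@H](C2(c3ccc(OC)c(OC)c3)SCCS2)[C@H]1C(O)c1cc(OC)c(OC)c(OC)c1 | intermediate
8 | (2R,3R)-triol (carbinol epimeric mixture) | OC[C@H](C(O)c1cc(OC)c(OC)c(OC)c1)[C@H](CO)C1(c2ccc(OC)c(OC)c2)SCCS1 | intermediate
9 | (2S,3R,4R)-THF thioketal alcohol | COc1ccc(cc1OC)C2(SCCS2)[C@H]3CO[C@H](c4cc(OC)c(OC)c(OC)c4)[C@H]3CO | intermediate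
10 | water | O | reagent
11 | magnone B, (3,4-dimethoxyphenyl)[(3R,4R,5S)-4-(hydroxymethyl)-5-(3,4,5-trimethoxyphenyl)oxolan-3-yl]methanone | COc1ccc(C(=O)[C@H]2CO[C@H](c3cc(OC)c(OC)c(OC)c3)[C@H]2CO)cc1OC | target

**Totals:** 6 steps; longest linear sequence 6.

**Three steps most likely to fail**
1. **Step 1 (proposed new Stetter reaction).** The electron-rich aldehyde may favour benzoin formation, conversion or ee may be low, or C8′ may racemize by enolization and E1cB ring-opening.
   - Fallback: Friedel–Crafts acylation of veratrole with (±)-5-oxotetrahydrofuran-3-carbonyl chloride (from paraconic acid), then preparative chiral SFC/HPLC to isolate (R)-3. This uses known chemistry and abandons the catalytic asymmetric route.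
2. **Step 5 (cyclodehydration).** Styrene elimination, oligomerization, sulfur participation or modest C7 selectivity could occur.
   - Fallback: silylate the less hindered C9 primary hydroxyl (TBSCl, imidazole), separate the carbinol epimers of 8, and close the ring by Mitsunobu SN2 (PPh3, DIAD) with inversion at C7. Then remove the silyl group with TBAF.
3. **Step 6 (dithiolane hydrolysis).** C8′ may epimerize, the electron-rich arenes may be attacked, or the hydrolysis may be sluggish.
   - Fallback: replace Step 2 with NaBH4 reduction and TBS protection of the aroyl group as the benzylic silyl ether. Carry it through Steps 3–5, then remove TBS with TBAF and oxidize the benzylic alcohol selectively with MnO2 to restore the ketone.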